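## Structural features

The target joins a fully substituted benzene ring (2,4,6-trihydroxy, 1,3-diformyl) through one benzylic methine, C1′, to a guaiane-type hydroazulene. Guaiane numbering is used: ring A is the cyclopentane C1–C5, ring B the seven-membered ring C1, C5–C10, C11 the carbinol carbon on C7, C14 and C15 the methyls on C10 and C4, and C2′–C3′ the isobutyl chain. Rings A and B share the C1–C5 bond, and the only terpene alkene, C5=C6, is trisubstituted, endocyclic in ring B and exocyclic to ring A. There are five stereocentres, C1′ (S), C4 (R, quaternary), C1 (R), C7 (R) and C10 (R). C1′ is bonded to C4 and C1 to C10, while C7 stands alone; H-1, H-10, C11 and the C4–C1′ bond lie on one face (called α here), CH3-14, CH3-15 and H-7 on the other. The fragile groups are the aryl aldehydes and acidic phenols (a vinylogous acid that condenses with amines and hydrazines), the tertiary C11 alcohol (ionisation) and the C5=C6 bond next to quaternary C4 (cationic shifts). The real difficulty is the C1′–C4 junction: a tertiary benzylic carbon between a quaternary carbon and an arene with oxygen in both ortho positions, in a fixed configuration relative to C4. The key step uses the fact that C1′ carries the arene carbon, C2′, C4 and one hydrogen, so it has the oxidation level of an aldehyde carbon on C4; because C4 is quaternary, this aldehyde cannot enolise and its quinone methide cannot tautomerise to a styrene. The terpene half maps onto (−)-α-gurjunene, which has C1, C7 and C10 in the required configuration and whose C6–C11 cyclopropane bond is the latent form of both the C5=C6 alkene and the C11 carbinol.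

## Logic of the disconnections

10 ⇒ 9. No skeletal bond is cut; C3′ is taken back to an sp2 carbon (C3′=CH2). The reason is that a saturated isobutyl nucleophile cannot be delivered to C1′ in the presence of two aryl aldehydes, whereas a methallyl unit can come from a mild π-nucleophile. The demand on the forward step is reduction of a 1,1-disubstituted alkene without touching C5=C6 or the formyl groups.

9 ⇒ 3 + 6 + 7 (through 8). The aryl–C1′ and C1′–C2′ bonds are cut, leaving C1′ as the carbonyl carbon of 3. This removes the whole arene and the side chain in one operation and leaves the hindered C4–C1′ bond in place. The forward step must condense a neopentyl aldehyde with the one free ring position of 6, trap the resulting quinone methide with 7 faster than anything else, and select one face of C1′ under the sole influence of C4.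

3 ⇒ 2. Only the oxidation level of the C4 one-carbon substituent changes. The alcohol is what a formaldehyde addition delivers. The forward oxidation must leave the tertiary C11 alcohol and the alkene alone.

2 ⇒ 1. The C4–CH2OH bond and the C11–O bond are cut and the C6–C11 bond is re-formed. This returns the diol to a commercial sesquiterpene that already holds C1, C7 and C10. The forward step must bring a one-carbon electrophile to C4 on the α face and let the resulting cyclopropylcarbinyl cation open towards C11 before it does anything else.

6 ⇒ 4 (through 5). The two aryl–CHO bonds are cut, back to the symmetrical triphenol. The forward formylation must stop after two of the three equivalent positions.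

## Other disconnections considered

Alternative 1: The cut is the C1–C5 bond of ring A. It leads back to the trans-decalin A1, in which C1 is still bonded to C6, C6 carries the tertiary hydroxyl and C5 an equatorial mesylate. The arene is carried as its trimethyl ether and the C11 hydroxyl as a triethylsilyl ether. In the forward step KOtBu would form the C6 alkoxide of A1; the C1–C6 bond, antiperiplanar to C5–O, would migrate to C5 with loss of mesylate (semipinacol ring contraction and expansion) to give the cis-fused hydroazulen-6-one A2.
- In its favour: the shift is stereospecific (inversion at C5, retention at C1), six-membered rings give well-understood control, and the isobutyl group is present from the start, so no chemoselective hydrogenation is needed. On these three points it is the better plan.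
- Against it here: the C6 carbonyl of A2 must become the C5=C6 alkene with regiocontrol between two tertiary α-hydrogens (C5–H, C7–H). The arene still needs two formylations and three O-demethylations that the tertiary alcohol and the alkene must survive. The C1′–C4 pair has to be built on the decalin by separate chemistry, so that problem is moved, not solved.
- Comparison: the mechanisms are equally well founded. Structurally the chosen plan starts with the complete terpene skeleton and three of its stereocentres. On step count it is five steps against well over fifteen.

Alternative 2: The cut is the C1–C10 bond of ring B. It leads back to the seven-membered allylic lactone A3 (O–C8 bond, (E)-propenyl on C8, cis to the C7 side chain). In the forward step LiN(iPr)2 and Me3SiCl would give the silyl dienol ether of A3; a [3,3] shift through the boat-like transition state that the ring imposes would form C1–C10, break O–C8 and release C2 as the carboxylic acid of A4.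
- In its favour: one sigmatropic step makes the carbocycle and sets C1 and C10 by chirality transfer from C8 and the alkene geometry. This is more predictable than an intermolecular facial selection, a point on which it is the better plan.
- Against it here: ring A is still open in A4, and the C2–C3 bond must be made from an acid and a vinyl group with adjustment of carbon count. A4 has three alkenes of which only C5=C6 may survive. C1 is doubly activated and epimerisable, and the dienolate can react at its γ-position. The C1′–C4 pair and the late arene functionalisation remain open as in Alternative 1.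
- Comparison: the stereocentres it sets so neatly come free with 1 in the chosen plan, and the step count is several times higher.

Alternative 3: The cut runs through the arene, at the two ring bonds between the C–OH carbons flanking the ipso carbon and the two ester-bearing carbons. In the forward step the C1′-substituted malonyl dichloride A5 would doubly C-acylate dimethyl 3-oxoglutarate A6 (MgCl2, NEt3), and the cyclic triketone would enolise to the isophthalate A7.
- In its favour: the substitution pattern is fixed by construction, no quinone methide or π-nucleophile has to be controlled, and the C11 hydroxyl is protected. On regiochemical certainty it is the equal of the chosen plan (6 has only one free position), and on chemoselectivity of the coupling it is the better one.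
- Against it here: A5 would have to be made from 3 by chain extension and a conjugate addition of the isobutyl group, which meets the same facial problem at C1′. A malonyl dichloride with this α-substituent can lose HCl to a ketene. The two esters of A7 must be taken down to aldehydes on a free phloroglucinol, through benzylic alcohols that expel water easily, and the silyl ether must be removed.
- Comparison: it is equal on C1′ control, since both plans rely on C4, and roughly twice as long.

Key step: step 4

Assumption: carbon electrophiles are taken to enter C4 of (−)-α-gurjunene on the α face (the face of H-1), away from ring B and CH3-14, which is what the C4 configuration of the target requires.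

## Route

Step 1
Reactants: 1 (−)-α-gurjunene
Product: 2 (1R,4S,7R,10R)-4-(hydroxymethyl)guai-5-en-11-ol
Conditions: 37% aq. CH2O (methanol-free, 8 equiv), TsOH·H2O (5 mol %), 1,4-dioxane, 0 °C → rt
Reagents that add atoms: formaldehyde, C=O; water, O
Why: Prins reaction of a vinylcyclopropane: protonated formaldehyde attacks C4 of the tetrasubstituted C4=C5 bond, the cyclopropylcarbinyl cation at C5 opens its aligned C6–C11 bond to give the C5=C6 alkene and the tertiary C11 cation, and water captures it (the reaction type known for 2-carene and aldehydes). Protonation and formaldehyde addition are both first order in acid, so a high formaldehyde concentration favours the carbon electrophile. C4 is set by attack on the α face, and C1, C7 and C10 are not touched.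

Step 2
Reactants: 2 (1R,4S,7R,10R)-4-(hydroxymethyl)guai-5-en-11-ol
Product: 3 (1R,4S,7R,10R)-11-hydroxyguai-5-ene-4-carbaldehyde
Conditions: Dess–Martin periodinane (1.3 equiv), pyridine, CH2Cl2, 0 °C → rt
Reagents that add atoms: none
Why: Dess–Martin oxidation of the neopentyl primary alcohol; the tertiary C11 alcohol cannot be oxidised, and the α-quaternary aldehyde can neither enolise nor epimerise.

Step 3
Reactants: 4 phloroglucinol
Product: 6 2,4-diformylphloroglucinol (2,4,6-trihydroxybenzene-1,3-dicarbaldehyde), via bis(iminium) salt 5 (not isolated)
Conditions: POCl3 (2.2 equiv), DMF (2.2 equiv), 1,4-dioxane, 0 °C → rt; then H2O, rt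
Reagents that add atoms: N,N-dimethylformamide, CN(C)C=O; water, O
Why: Vilsmeier–Haack formylation of the most electron-rich arene available; each iminium group lowers the reactivity of the ring, so two equivalents of reagent stop at the bis(iminium) salt, which water hydrolyses to the dialdehyde with one ring C–H left.

Step 4
Reactants: 3 (1R,4S,7R,10R)-11-hydroxyguai-5-ene-4-carbaldehyde; 6 2,4-diformylphloroglucinol; 7 methallyltrimethylsilane
Product: 9 methallyl analogue of the target (C3′=CH2; 1′S,1R,4R,7R,10R), via ortho-quinone methide 8 (not isolated)
Conditions: ethylenediammonium diacetate (20 mol %), 7 (5 equiv), 1,4-dioxane, 80 °C, sealed tube; aq. NaH2PO4 work-up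
Reagents that add atoms: none
Why: The amine salt turns the non-enolisable aldehyde 3 into an iminium ion that the free ring carbon of 6 attacks (Knoevenagel/Mannich-type condensation), and loss of the amine gives the ortho-quinone methide 8, which cannot tautomerise to a styrene because C4 has no hydrogen. The allylsilane 7 adds through its terminal CH2 to C1′ of 8 (conjugate addition of Hosomi–Sakurai type); the tertiary β-silyl cation gives up its silyl group to the water released in the condensation, and rearomatisation of the phloroglucinol makes the addition irreversible. The closest known reaction type is the domino Knoevenagel/ortho-quinone-methide trapping of formylated phloroglucinols with aldehydes and alkenes, together with conjugate allylation of quinone methides by allylsilanes. No ring is closed: attack of the phenoxide oxygen on the β-silyl cation would be a six-membered closure, but its leaving group is a vinylogous carboxylate, so it should be reversible and desilylation the irreversible exit. C1′ is the only new stereocentre and is controlled by the adjacent quaternary C4 in a Felkin–Anh sense: the bulkiest C4 substituent (C5 with ring B and H-6) lies anti to the incoming silane, CH2-3 eclipses the exocyclic C=C, and the silane enters from the open outer side past CH3-15, which gives 1′S. Chemoselectivity is needed among three aldehydes and two alkenes: without a strong Lewis acid 7 does not add to 3, the formyl groups of 6 are deactivated vinylogous acids, and C5=C6 is shielded by C4. The tertiary C11 alcohol survives because the medium is only weakly acidic.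

Step 5
Reactants: 9 methallyl analogue of the target
Product: 10 target, 5-[(1S)-1-[(1R,3aR,4R,7R)-7-(2-hydroxypropan-2-yl)-1,4-dimethyl-1,2,3,3a,4,5,6,7-octahydroazulen-1-yl]-3-methylbutyl]-2,4,6-trihydroxybenzene-1,3-dicarbaldehyde
Conditions: H2 (1 atm), RhCl(PPh3)3 (5 mol %), toluene/EtOH (1:1), rt
Reagents that add atoms: none
Why: Homogeneous hydrogenation with RhCl(PPh3)3 discriminates by substitution: the terminal 1,1-disubstituted alkene is reduced, while the trisubstituted C5=C6 bond beside quaternary C4 is not, and at room temperature the hydrogen-bonded aryl aldehydes should not decarbonylate. C3′ becomes CH(CH3)2, so no stereocentre is formed or disturbed.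

## Compound list

1 | (−)-α-gurjunene, (1aR,4R,4aR,7bS)-1,1,4,7-tetramethyl-1a,2,3,4,4a,5,6,7b-octahydro-1H-cyclopropa[e]azulene | CC1=C2[C@H]3[C@H](C3(C)C)CC[C@@H](C)[C@H]2CC1 | starting material
2 | (1R,4S,7R,10R)-4-(hydroxymethyl)guai-5-en-11-ol; [(1S,3aR,4R,7R)-7-(2-hydroxypropan-2-yl)-1,4-dimethyl-1,2,3,3a,4,5,6,7-octahydroazulen-1-yl]methanol | OC[C@@]1(C)CC[C@H]2C1=C[C@H](C(C)(C)O)CC[C@H]2C | intermediate
3 | (1R,4S,7R,10R)-11-hydroxyguai-5-ene-4-carbaldehyde; (1S,3aR,4R,7R)-7-(2-hydroxypropan-2-yl)-1,4-dimethyl-1,2,3,3a,4,5,6,7-octahydroazulene-1-carbaldehyde | O=C[C@@]1(C)CC[C@H]2C1=C[C@H](C(C)(C)O)CC[C@H]2C | intermediate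
4 | phloroglucinol (benzene-1,3,5-triol) | Oc1cc(O)cc(O)c1 | starting material
5 | 2,4-bis[(dimethyliminio)methyl]phloroglucinol dichloride (bis(iminium) salt, not isolated) | C[N+](C)=Cc1c(O)cc(O)c(C=[N+](C)C)c1O.[Cl-].[Cl-] | intermediate
6 | 2,4-diformylphloroglucinol (2,4,6-trihydroxybenzene-1,3-dicarbaldehyde) | O=Cc1c(O)cc(O)c(C=O)c1O | intermediate
7 | methallyltrimethylsilane, trimethyl(2-methylprop-2-en-1-yl)silane | CC(=C)C[Si](C)(C)C | starting material
8 | ortho-quinone methide of 3 and 6 (exocyclic C1′=C(ring); ring carbonyl ortho to it; exocyclic alkene geometry left open, the two forms interconvert by proton shift; not isolated) | O=C1C(C=O)=C(O)C(C=O)=C(O)C1=C[C@@]2(C)CC[C@H]3C2=C[C@H](C(C)(C)O)CC[C@H]3C | intermediate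
9 | 5-[(1S)-1-[(1R,3aR,4R,7R)-7-(2-hydroxypropan-2-yl)-1,4-dimethyl-1,2,3,3a,4,5,6,7-octahydroazulen-1-yl]-3-methylbut-3-en-1-yl]-2,4,6-trihydroxybenzene-1,3-dicarbaldehyde | CC(=C)C[C@H](c1c(O)c(C=O)c(O)c(C=O)c1O)[C@@]1(C)CC[C@H]2C1=C[C@H](C(C)(C)O)CC[C@H]2C | intermediate
10 | 5-[(1S)-1-[(1R,3aR,4R,7R)-7-(2-hydroxypropan-2-yl)-1,4-dimethyl-1,2,3,3a,4,5,6,7-octahydroazulen-1-yl]-3-methylbutyl]-2,4,6-trihydroxybenzene-1,3-dicarbaldehyde | CC(C)C[C@H](c1c(O)c(C=O)c(O)c(C=O)c1O)[C@@]1(C)CC[C@H]2C1=C[C@H](C(C)(C)O)CC[C@H]2C | target

## Step count and least certain steps

Total: 5 steps. Longest linear sequence: 4 steps (1 → 2 → 3 → 9 → 10); step 3 is a one-step branch that joins at step 4.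

**Step 4 (key step).**
- What may go wrong: poor or reversed facial selectivity at C1′. The Felkin–Anh rotamer that leads to 1′S presses CH2-3 against an ortho oxygen of the quinone methide, and the rotamer with CH3-15 eclipsed, which relieves that strain, exposes the opposite face.
- Also possible: slow condensation at the neopentyl aldehyde, so that protodesilylation of 7 by the acidic phenol outruns formation of 8, and closure through the phenoxide oxygen in place of desilylation.
- Fallback, from 1 and 6, returning at 10: the polarity of the union is reversed. Compound 6 is condensed with 3-methylbutanal under the same amine catalysis in aqueous 1,4-dioxane at 60–80 °C to the isopentyl ortho-quinone methide F1. The C4=C5 bond of 1 adds through C4 to its methide carbon, the cyclopropylcarbinyl cation opens, and water captures C11, giving 10 directly. This is the known alkylation of terpene alkenes by formylphloroglucinol quinone methides. C4 and C1′ are then set together in the approach of two trigonal carbons, so a failure of acyclic control by C4 in step 4 does not carry over.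

**Step 1.**
- What may go wrong: protonation of the C4=C5 bond competing with formaldehyde addition (ring opening and hydration without the new carbon), attack on the β face, loss of H-1 in an ene sense with the cyclopropane left intact, or a second addition of formaldehyde to the product alkene.
- Fallback, from 1, returning at 2: the carbon is delivered by a [2,3]-sigmatropic shift and not by a cationic addition.
  - Epoxidation of 1 (mCPBA, NaHCO3, CH2Cl2, 0 °C) gives the 4,5-epoxide F2; either face serves.
  - Dilute HClO4 in aqueous THF opens it at C5 with the same cyclopropane opening and hydration to 4-hydroxyguai-5-en-11-ol F3; here the proton is the intended electrophile.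
  - Oxidative transposition with pyridinium chlorochromate, C5H5NH[CrO3Cl], in CH2Cl2 gives 11-hydroxyguai-4-en-6-one F4, which erases C4.
  - Luche reduction (NaBH4, CeCl3·7H2O, MeOH, −78 °C), with hydride entering anti to the C7 side chain, gives the 6α-alcohol F5.
  - KH and Bu3SnCH2I in THF give the 6-O-(tributylstannyl)methyl ether F6.
  - Excess n-BuLi at −78 °C starts the Still–Wittig [2,3] rearrangement, which moves the CH2O unit suprafacially from O6 to the α face of C4 and re-forms C5=C6, giving 2.
  - This is six known steps in place of one, but C4 then follows from the C6 carbinol and not from the facial preference of an intermolecular electrophile.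

**Step 5.**
- What may go wrong: migration of the 1,1-disubstituted alkene into the trisubstituted position by a rhodium hydride, after which it would resist reduction, or chelation-assisted insertion of rhodium into a formyl C–H bond next to a phenol.
- Fallback, from 9, returning at 10, with no new compound (F0): radical hydrogen-atom-transfer hydrogenation with Mn(dpm)3 (tris(dipivaloylmethanato)manganese), PhSiH3 and t-BuOOH in i-PrOH at rt. The hydrogen atoms are delivered one at a time to the terminal alkene through a tertiary radical, without metal–alkyl or acyl–metal intermediates that could isomerise or decarbonylate; hindered C5=C6 reacts far more slowly.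

## Further compounds

F1 | step 4 | isopentyl ortho-quinone methide of 6 and 3-methylbutanal | CC(C)CC=C1C(=O)C(C=O)=C(O)C(C=O)=C1O
F2 | step 1 | 4α,5α-epoxide of (−)-α-gurjunene (α face drawn; the β-epoxide serves equally) | C[C@]12CC[C@H]3[C@]1(O2)[C@H]1[C@H](C1(C)C)CC[C@H]3C
F3 | step 1 | 4α-hydroxyguai-5-en-11-ol (C1, C7, C10 as in 1) | C[C@]1(O)CC[C@H]2C1=C[C@H](C(C)(C)O)CC[C@H]2C
F4 | step 1 | 11-hydroxyguai-4-en-6-one (C1, C7, C10 as in 1) | CC1=C2C(=O)[C@H](C(C)(C)O)CC[C@@H](C)[C@H]2CC1
F5 | step 1 | guai-4-ene-6α,11-diol (6R; C1, C7, C10 as in 1) | CC1=C2[C@H](O)[C@H](C(C)(C)O)CC[C@@H](C)[C@H]2CC1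
F6 | step 1 | 6α-[(tributylstannyl)methoxy]guai-4-en-11-ol | CC1=C2[C@H](OC[Sn](CCCC)(CCCC)CCCC)[C@H](C(C)(C)O)CC[C@@H](C)[C@H]2CC1
F0 | step 5 | none | none
A1 | alternative 1 | trans-decalin 6-ol 5-mesylate (C1–C6 bond, 6β-OH, 5β equatorial OMs, trimethoxyaryl, 11-O-triethylsilyl) | CC(C)C[C@H](c1c(OC)cc(OC)cc1OC)[C@@]1(C)CC[C@H]2[C@](O)([C@@H]1OS(C)(=O)=O)[C@H](C(C)(C)O[Si](CC)(CC)CC)CC[C@H]2C
A2 | alternative 1 | cis-fused hydroazulen-6-one (trimethoxyaryl, 11-O-triethylsilyl) | CC(C)C[C@H](c1c(OC)cc(OC)cc1OC)[C@@]1(C)CC[C@H]2[C@@H]1C(=O)[C@H](C(C)(C)O[Si](CC)(CC)CC)CC[C@H]2C
A3 | alternative 2 | seven-membered allylic lactone (O–C8 bond, (E)-propenyl on C8 cis to the C7 side chain) | C/C=C/[C@@H]1OC(=O)CC(=C[C@@H]1C(C)(C)O[Si](CC)(CC)CC)[C@](C)(C=C)[C@H](CC(C)C)c1c(OC)cc(OC)cc1OC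
A4 | alternative 2 | cyclohepta-2,5-diene carboxylic acid with C1, C7 and C10 set | OC(=O)[C@H]1C(=C[C@H](C(C)(C)O[Si](CC)(CC)CC)C=C[C@H]1C)[C@](C)(C=C)[C@H](CC(C)C)c1c(OC)cc(OC)cc1OC
A5 | alternative 3 | C1′-substituted malonyl dichloride (11-O-triethylsilyl) | ClC(=O)C(C(Cl)=O)[C@@H](CC(C)C)[C@@]1(C)CC[C@H]2C1=C[C@H](C(C)(C)O[Si](CC)(CC)CC)CC[C@H]2C
A6 | alternative 3 | dimethyl 3-oxoglutarate | COC(=O)CC(=O)CC(=O)OC
A7 | alternative 3 | dimethyl 2,4,6-trihydroxy-5-alkylisophthalate with the full skeleton (11-O-triethylsilyl) | CC(C)C[C@H](c1c(O)c(C(=O)OC)c(O)c(C(=O)OC)c1O)[C@@]1(C)CC[C@H]2C1=C[C@H](C(C)(C)O[Si](CC)(CC)CC)CC[C@H]2C
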